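## Retrosynthetic overview

1. Target 18 is an erythro-(7S,8R) syringylglycerol 8-O-4' aryl ether whose ring B carries an (8'S)-2,3-dihydroxypropyl chain. The last step is one global hydrogenolysis of the three benzyl ethers of 17.
2. C9H2OH is traced back to a vinyl group (C9=C10, one carbon excised). This reveals homoallylic alcohol 14 and the disconnection C7–C8: ring A aldehyde 11 plus ring B (E)-γ-aryloxyallylboronate 12, which is made in the flask from alkenylboronate 9.
3. Enabling feature: C8 bears the ether oxygen to C4' of ring B and lies between the benzylic carbinol C7 on ring A and C9. O–C8=C9 can therefore be an aryl enol ether with boron on C10, and the anti C7–OH/C8–OAr pair maps onto a chair transition state.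
4. Boronate 9 comes from phenol 7 by propargylation and hydroboration. C8' of 7 comes from (S)-benzyl glycidyl ether 3, opened by the aryl Grignard reagent derived from 1.
5. No ring is formed in the route: both benzene rings are bought (1 and syringaldehyde 10).

Key step: step 8

Numbering: neolignan numbering is used. C7/C8/C9 is the glycerol chain on ring A, C1'–C6' is ring B, C7'/C8'/C9' is its propyl chain, and C10 is the extra vinyl carbon that is removed.

Assumption: the sense of induction known for (R)-TRIP with aromatic aldehydes (allyl transfer to the Re face) is taken to hold for 11. With the CIP ranking OH > C8 > aryl, this face corresponds to (7S).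

## Route

Step 1
Reactants: 1 4-bromo-2,6-dimethoxyphenol
Product: 2 5-bromo-1,3-dimethoxy-2-(methoxymethoxy)benzene
Conditions: MOMCl, iPr2NEt, CH2Cl2, 0 °C → rt
Reagents that add atoms: chloromethyl methyl ether, COCCl
Why: Base-mediated O-alkylation of the phenol (MOM acetal formation, Williamson type) removes the acidic proton that would quench the Grignard reagent of step 2; no stereocentre is involved.

Step 2
Reactants: 2 5-bromo-1,3-dimethoxy-2-(methoxymethoxy)benzene; 3 (S)-benzyl glycidyl ether
Product: 5 (2S)-1-(benzyloxy)-3-[3,5-dimethoxy-4-(methoxymethoxy)phenyl]propan-2-ol, via aryl Grignard reagent 4 (not isolated)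
Conditions: Mg, THF, reflux; then CuI (10 mol %), 3, −30 → 0 °C; H2O quench
Reagents that add atoms: none
Why: Copper-catalysed SN2 opening of a terminal epoxide by an aryl Grignard reagent takes place at the unsubstituted CH2, so the C–O bond at the stereocentre is untouched and C8' (S) is carried over from chiral-pool epoxide 3.

Step 3
Reactants: 5 (2S)-1-(benzyloxy)-3-[3,5-dimethoxy-4-(methoxymethoxy)phenyl]propan-2-ol
Product: 6 5-[(2S)-2,3-bis(benzyloxy)propyl]-1,3-dimethoxy-2-(methoxymethoxy)benzene
Conditions: NaH, BnBr, Bu4NI (cat.), THF–DMF, 0 °C → rt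
Reagents that add atoms: benzyl bromide, BrCc1ccccc1
Why: Williamson ether synthesis on the sodium alkoxide; the MOM acetal and the aryl methyl ethers are inert to NaH and the stereocentre is not involved.

Step 4
Reactants: 6 5-[(2S)-2,3-bis(benzyloxy)propyl]-1,3-dimethoxy-2-(methoxymethoxy)benzene
Product: 7 4-[(2S)-2,3-bis(benzyloxy)propyl]-2,6-dimethoxyphenol
Conditions: HCl (cat.), MeOH, 45 °C
Reagents that add atoms: none
Why: Acid-catalysed acetal exchange (methanolysis) cleaves the aryl MOM acetal, while alkyl benzyl ethers and aryl methyl ethers are stable to dilute methanolic HCl.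

Step 5
Reactants: 7 4-[(2S)-2,3-bis(benzyloxy)propyl]-2,6-dimethoxyphenol
Product: 8 5-[(2S)-2,3-bis(benzyloxy)propyl]-1,3-dimethoxy-2-(prop-2-yn-1-yloxy)benzene
Conditions: propargyl bromide, K2CO3, DMF, rt
Reagents that add atoms: propargyl bromide, C#CCBr
Why: Williamson ether synthesis: the hindered but acidic 2,6-dimethoxyphenol is the only nucleophile and propargyl bromide is an unhindered SN2 partner.

Step 6
Reactants: 8 5-[(2S)-2,3-bis(benzyloxy)propyl]-1,3-dimethoxy-2-(prop-2-yn-1-yloxy)benzene
Product: 9 2-[(E)-3-{4-[(2S)-2,3-bis(benzyloxy)propyl]-2,6-dimethoxyphenoxy}prop-1-en-1-yl]-4,4,5,5-tetramethyl-1,3,2-dioxaborolane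
Conditions: HBpin, Cp2ZrHCl (10 mol %), Et3N (10 mol %), neat, 60 °C
Reagents that add atoms: pinacolborane, [H]B1OC(C)(C)C(C)(C)O1
Why: Zirconocene hydride-catalysed hydroboration of a terminal alkyne is a syn, anti-Markovnikov addition and should give only the (E)-1-alkenylboronate.

Step 7
Reactants: 10 syringaldehyde (4-hydroxy-3,5-dimethoxybenzaldehyde)
Product: 11 4-(benzyloxy)-3,5-dimethoxybenzaldehyde
Conditions: BnBr, K2CO3, DMF, 60 °C
Reagents that add atoms: benzyl bromide, BrCc1ccccc1
Why: Williamson ether synthesis masks the ring A phenol, which would otherwise deactivate the aldehyde as its phenoxide and interfere with the acid catalyst of step 8.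

Step 8
Reactants: 9 2-[(E)-3-{4-[(2S)-2,3-bis(benzyloxy)propyl]-2,6-dimethoxyphenoxy}prop-1-en-1-yl]-4,4,5,5-tetramethyl-1,3,2-dioxaborolane; 11 4-(benzyloxy)-3,5-dimethoxybenzaldehyde
Product: 14 (1S,2R)-1-[4-(benzyloxy)-3,5-dimethoxyphenyl]-2-{4-[(2S)-2,3-bis(benzyloxy)propyl]-2,6-dimethoxyphenoxy}but-3-en-1-ol, via (E)-γ-aryloxyallylboronate 12 (not isolated), via pinacol borate ester 13 (not isolated)
Conditions: [Ir(cod)(PPh2Me)2]PF6 (2 mol %, H2-activated, H2 purged), CH2Cl2, rt; then 11, (R)-TRIP (5 mol %), 4 Å MS, −30 °C; aq NaHCO3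
Reagents that add atoms: none
Why: The H2-activated cationic iridium hydride moves the C=C of 9 by insertion/β-hydride elimination out of conjugation with boron and into conjugation with the aryl ether oxygen, giving (E)-γ-aryloxyallylboronate 12, which adds to aldehyde 11 through a closed six-membered chair (type I allylboration, γ-attack with allyl transposition) in which (R)-TRIP hydrogen-bonds to the pseudoaxial pinacol oxygen and the formyl C–H, and borate 13 is hydrolysed on work-up. The closest known reaction types are the iridium-catalysed isomerisation of (E)-3-alkoxy-1-propenylboronates to (E)-γ-alkoxyallylboronates, the chiral phosphoric acid-catalysed anti-alkoxyallylboration of aromatic aldehydes, and the one-pot pairing of a cationic iridium isomerisation catalyst with a chiral phosphoric acid. No ring of the target is closed; the only cycle is the transient B–O–C7–C8–C9–C10 chair of the transition state. C7 (S) is controlled by the catalyst, which opens the Re face of 11, and C8 (R) is controlled by the E geometry of 12, whose aryloxy group sits equatorial in the chair so that C7–OH and C8–OAr come out anti (erythro). The step needs E over Z geometry, catalysed over background addition and indifference to the existing C8' centre: the first is secured by the bulky 2,6-dimethoxyaryl ether under the E-selective iridium catalyst, the second by the sluggishness of a pinacol boronate towards the electron-rich aldehyde 11 at −30 °C without acid, and the third by the seven bonds between C8 and C8'. The aryl enol ether of 12 is less basic than an alkyl enol ether, which should protect it from protonation by the acid catalyst.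

Step 9
Reactants: 14 (1S,2R)-1-[4-(benzyloxy)-3,5-dimethoxyphenyl]-2-{4-[(2S)-2,3-bis(benzyloxy)propyl]-2,6-dimethoxyphenoxy}but-3-en-1-ol
Product: 17 (1S,2R)-1-[4-(benzyloxy)-3,5-dimethoxyphenyl]-2-{4-[(2S)-2,3-bis(benzyloxy)propyl]-2,6-dimethoxyphenoxy}propane-1,3-diol, via vicinal diol 15 (not isolated), via aldehyde 16 (not isolated)
Conditions: OsO4 (2 mol %), NaIO4, 2,6-lutidine, dioxane–H2O, rt; extraction; then NaBH4, MeOH, 0 °C
Reagents that add atoms: osmium tetroxide, O=[Os](=O)(=O)=O; sodium periodate (terminal oxidant that refills the osmium oxo groups), [Na+].[O-]I(=O)(=O)=O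
Why: Lemieux–Johnson oxidation (catalytic dihydroxylation, then periodate glycol cleavage) excises C10 from the only alkene, the lutidine buffer keeps the β-hydroxy-α-aryloxy aldehyde 16 from epimerising, and immediate borohydride reduction fixes C9 as CH2OH with C7 and C8 unchanged.

Step 10
Reactants: 17 (1S,2R)-1-[4-(benzyloxy)-3,5-dimethoxyphenyl]-2-{4-[(2S)-2,3-bis(benzyloxy)propyl]-2,6-dimethoxyphenoxy}propane-1,3-diol
Product: 18 (1S,2R)-2-{4-[(2S)-2,3-dihydroxypropyl]-2,6-dimethoxyphenoxy}-1-(4-hydroxy-3,5-dimethoxyphenyl)propane-1,3-diol (target)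
Conditions: H2 (1 atm), 10 % Pd/C, EtOAc–EtOH, rt
Reagents that add atoms: none
Why: Catalytic hydrogenolysis of benzyl ethers under neutral conditions frees the phenol and the two side-chain hydroxyls in one operation, and the secondary benzylic C7–OH, a poor leaving group next to the bulky C8 substituent, should be cleaved far more slowly than the O-benzyl groups.

## Compound list

1 | 4-bromo-2,6-dimethoxyphenol | COc1cc(Br)cc(OC)c1O | starting material
2 | 5-bromo-1,3-dimethoxy-2-(methoxymethoxy)benzene | COCOc1c(OC)cc(Br)cc1OC | intermediate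
3 | (S)-benzyl glycidyl ether | c1ccccc1COC[C@@H]2CO2 | starting material
4 | [3,5-dimethoxy-4-(methoxymethoxy)phenyl]magnesium bromide (not isolated) | COCOc1c(OC)cc([Mg]Br)cc1OC | intermediate
5 | (2S)-1-(benzyloxy)-3-[3,5-dimethoxy-4-(methoxymethoxy)phenyl]propan-2-ol | COCOc1c(OC)cc(C[C@H](O)COCc2ccccc2)cc1OC | intermediate
6 | 5-[(2S)-2,3-bis(benzyloxy)propyl]-1,3-dimethoxy-2-(methoxymethoxy)benzene | COCOc1c(OC)cc(C[C@H](OCc2ccccc2)COCc2ccccc2)cc1OC | intermediate
7 | 4-[(2S)-2,3-bis(benzyloxy)propyl]-2,6-dimethoxyphenol | COc1cc(C[C@H](OCc2ccccc2)COCc2ccccc2)cc(OC)c1O | intermediate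
8 | 5-[(2S)-2,3-bis(benzyloxy)propyl]-1,3-dimethoxy-2-(prop-2-yn-1-yloxy)benzene | C#CCOc1c(OC)cc(C[C@H](OCc2ccccc2)COCc2ccccc2)cc1OC | intermediate
9 | (E)-3-aryloxyprop-1-enylboronic acid pinacol ester (aryl = 4-[(2S)-2,3-bis(benzyloxy)propyl]-2,6-dimethoxyphenyl) | CC1(C)OB(/C=C/COc2c(OC)cc(C[C@H](OCc3ccccc3)COCc3ccccc3)cc2OC)OC1(C)C | intermediate
10 | syringaldehyde | COc1cc(C=O)cc(OC)c1O | starting material
11 | 4-(benzyloxy)-3,5-dimethoxybenzaldehyde | COc1cc(C=O)cc(OC)c1OCc1ccccc1 | intermediate
12 | (E)-3-aryloxyprop-2-enylboronic acid pinacol ester, same aryl group as in 9 (not isolated) | CC1(C)OB(C/C=C/Oc2c(OC)cc(C[C@H](OCc3ccccc3)COCc3ccccc3)cc2OC)OC1(C)C | intermediate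
13 | C7-O-(pinacolatoboryl) derivative of 14 (not isolated) | COc1cc([C@H](OB2OC(C)(C)C(C)(C)O2)[C@@H](C=C)Oc2c(OC)cc(C[C@H](OCc3ccccc3)COCc3ccccc3)cc2OC)cc(OC)c1OCc1ccccc1 | intermediate
14 | (1S,2R)-1-[4-(benzyloxy)-3,5-dimethoxyphenyl]-2-{4-[(2S)-2,3-bis(benzyloxy)propyl]-2,6-dimethoxyphenoxy}but-3-en-1-ol | COc1cc([C@H](O)[C@@H](C=C)Oc2c(OC)cc(C[C@H](OCc3ccccc3)COCc3ccccc3)cc2OC)cc(OC)c1OCc1ccccc1 | intermediate
15 | butane-1,3,4-triol from dihydroxylation of 14, C7 and C8 as in 14, both epimers at the new carbinol (not isolated) | COc1cc([C@H](O)[C@@H](C(O)CO)Oc2c(OC)cc(C[C@H](OCc3ccccc3)COCc3ccccc3)cc2OC)cc(OC)c1OCc1ccccc1 | intermediate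
16 | (2S,3S)-3-[4-(benzyloxy)-3,5-dimethoxyphenyl]-2-{4-[(2S)-2,3-bis(benzyloxy)propyl]-2,6-dimethoxyphenoxy}-3-hydroxypropanal (not isolated) | COc1cc([C@H](O)[C@@H](C=O)Oc2c(OC)cc(C[C@H](OCc3ccccc3)COCc3ccccc3)cc2OC)cc(OC)c1OCc1ccccc1 | intermediate
17 | (1S,2R)-1-[4-(benzyloxy)-3,5-dimethoxyphenyl]-2-{4-[(2S)-2,3-bis(benzyloxy)propyl]-2,6-dimethoxyphenoxy}propane-1,3-diol | COc1cc([C@H](O)[C@@H](CO)Oc2c(OC)cc(C[C@H](OCc3ccccc3)COCc3ccccc3)cc2OC)cc(OC)c1OCc1ccccc1 | intermediate
18 | (1S,2R)-2-{4-[(2S)-2,3-dihydroxypropyl]-2,6-dimethoxyphenoxy}-1-(4-hydroxy-3,5-dimethoxyphenyl)propane-1,3-diol | COc1cc([C@H](O)[C@@H](CO)Oc2c(OC)cc(C[C@H](O)CO)cc2OC)cc(OC)c1O | target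

## Step count and risks

Total step count: 10. Longest linear sequence: 9 (steps 1–6, 8, 9 and 10, starting from 1).

Steps most likely to fail:

**Step 8.**
- **Risk:** The E geometry may leak during the isomerisation. The acid may protonate or protodeboronate the enol-ether allylboronate. Uncatalysed background addition may lower the facial selectivity. Residual iridium hydride may move the vinyl group of the product onward.
- **Fallback:** It sets out from 7 (with 11) and comes back to the route at 17. It forms the same C7–C8 bond by auxiliary-controlled aldol chemistry. Phenol 7 is O-alkylated with (S)-4-benzyl-3-(chloroacetyl)oxazolidin-2-one (K2CO3, NaI, acetone) to give the N-(aryloxyacetyl)oxazolidinone F1. Its dibutylboron Z-enolate (Bu2BOTf, iPr2NEt, CH2Cl2, −78 °C) adds to 11 in an Evans syn aldol reaction to give the (7R,8S) syn adduct F2, in which C8 already has the required configuration. LiBH4 (THF, 0 °C) removes the auxiliary reductively and gives the threo diol F3. A double Mitsunobu esterification (4-nitrobenzoic acid, PPh3, DIAD, THF) esterifies C9–OH and inverts C7, giving the erythro bis(4-nitrobenzoate) F4. Methanolysis (K2CO3, MeOH) then delivers 17.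

**Step 9.**
- **Risk:** The free β-hydroxy-α-aryloxy aldehyde may undergo retro-aldol fragmentation or epimerise at C8 while it waits for reduction.
- **Fallback:** It sets out from 14 and comes back at 17. It blocks the retro-aldol channel by masking C7–OH and splits the one-pot operation into controlled stages. Alcohol 14 is silylated (TESCl, imidazole, CH2Cl2) to the C7 triethylsilyl ether F5. Dihydroxylation (OsO4 cat., NMO, acetone–H2O) gives the isolated diol F6. Silica-supported NaIO4 in CH2Cl2 cleaves it under non-basic conditions to the silyl-protected aldehyde F7. This is reduced at once (NaBH4, EtOH, −20 °C) to the C7-O-TES alcohol F8. Any 1,3-silyl migration at this point is harmless, because TBAF (THF, 0 °C) frees both positions and gives 17.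

**Step 10.**
- **Risk:** The two aliphatic benzyl ethers are slow to cleave. During the time they need, the benzylic C7–O bond may be hydrogenolysed, especially once ring A is a free para-hydroxyphenyl group.
- **Fallback:** It sets out from 17 and comes back at 18. It shields the benzylic oxygen before the reduction. Diol 17 is converted (TBSOTf, 2,6-lutidine, CH2Cl2, 0 °C) into the C7,C9-bis(tert-butyldimethylsilyl) ether F9. Forcing hydrogenolysis (H2, Pd(OH)2/C, EtOAc) then removes all three benzyl groups and gives the bis-silyl phenol-diol F10. Buffered fluoride (TBAF–AcOH, THF, rt) releases 18 without exposing the benzylic alcohol to acid.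

## Further compounds

F1 | step 8 | (S)-4-benzyl-3-(2-{4-[(2S)-2,3-bis(benzyloxy)propyl]-2,6-dimethoxyphenoxy}acetyl)oxazolidin-2-one | COc1cc(C[C@H](OCc2ccccc2)COCc2ccccc2)cc(OC)c1OCC(=O)N1C(=O)OC[C@@H]1Cc1ccccc1
F2 | step 8 | Evans syn aldol adduct, (7R,8S), (S)-4-benzyloxazolidin-2-one imide at C9 | COc1cc([C@@H](O)[C@@H](C(=O)N4C(=O)OC[C@@H]4Cc5ccccc5)Oc2c(OC)cc(C[C@H](OCc3ccccc3)COCc3ccccc3)cc2OC)cc(OC)c1OCc1ccccc1
F3 | step 8 | threo (1R,2R) diastereomer of 17 | COc1cc([C@@H](O)[C@@H](CO)Oc2c(OC)cc(C[C@H](OCc3ccccc3)COCc3ccccc3)cc2OC)cc(OC)c1OCc1ccccc1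
F4 | step 8 | C7,C9-bis(4-nitrobenzoate) of 17 (erythro, C7 inverted) | COc1cc([C@H](OC(=O)c4ccc([N+](=O)[O-])cc4)[C@@H](COC(=O)c5ccc([N+](=O)[O-])cc5)Oc2c(OC)cc(C[C@H](OCc3ccccc3)COCc3ccccc3)cc2OC)cc(OC)c1OCc1ccccc1
F5 | step 9 | C7-O-triethylsilyl ether of 14 | COc1cc([C@H](O[Si](CC)(CC)CC)[C@@H](C=C)Oc2c(OC)cc(C[C@H](OCc3ccccc3)COCc3ccccc3)cc2OC)cc(OC)c1OCc1ccccc1
F6 | step 9 | C7-O-triethylsilyl ether of diol 15 (both epimers at the new carbinol) | COc1cc([C@H](O[Si](CC)(CC)CC)[C@@H](C(O)CO)Oc2c(OC)cc(C[C@H](OCc3ccccc3)COCc3ccccc3)cc2OC)cc(OC)c1OCc1ccccc1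
F7 | step 9 | C7-O-triethylsilyl ether of aldehyde 16 | COc1cc([C@H](O[Si](CC)(CC)CC)[C@@H](C=O)Oc2c(OC)cc(C[C@H](OCc3ccccc3)COCc3ccccc3)cc2OC)cc(OC)c1OCc1ccccc1
F8 | step 9 | C7-O-triethylsilyl ether of 17 | COc1cc([C@H](O[Si](CC)(CC)CC)[C@@H](CO)Oc2c(OC)cc(C[C@H](OCc3ccccc3)COCc3ccccc3)cc2OC)cc(OC)c1OCc1ccccc1
F9 | step 10 | C7,C9-bis(tert-butyldimethylsilyl) ether of 17 | COc1cc([C@H](O[Si](C)(C)C(C)(C)C)[C@@H](CO[Si](C)(C)C(C)(C)C)Oc2c(OC)cc(C[C@H](OCc3ccccc3)COCc3ccccc3)cc2OC)cc(OC)c1OCc1ccccc1
F10 | step 10 | C7,C9-bis(tert-butyldimethylsilyl) ether of 18 | COc1cc([C@H](O[Si](C)(C)C(C)(C)C)[C@@H](CO[Si](C)(C)C(C)(C)C)Oc2c(OC)cc(C[C@H](O)CO)cc2OC)cc(OC)c1O
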